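**Retrosynthetic overview**
1. Target 27 ⇐ 26 by one-pot syn-hydrogenation of the coumarin C3=C4 bond (sets both centres of the cis half) and hydrogenolysis of eight benzyl ethers.
2. 26 ⇐ C3–C3' bond by palladium-catalysed coupling of the zinc enolate of (4R)-dihydrocoumarin 11 with 3-bromocoumarin 23.
3. 11 ⇐ asymmetric copper hydride 1,4-reduction of neoflavone 10 ⇐ phloroglucinol 4 (from resorcinol by C–H borylation/oxidation) + aryl propiolate 8 (from 4-iodophenol + ethyl propiolate).
4. 23 ⇐ hydroquinone 20 + 8; the pentaoxygenated benzene ring of 20 ⇐ key step: two-carbon ring expansion of the four-membered ring of dibenzyl squarate 18 with benzyl ethynyl ether 16.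
5. Ring order: pentaoxygenated benzene ring (step 9), its pyranone ring (step 10); pyranone ring of the phloroglucinol half (step 4); the halves are joined and the second lactone ring is saturated last.

Assumption: benzyl bromide is treated as a protecting-group reagent; benzyl alcohol, whose oxygen atoms stay in the target, is numbered as a starting material (13), and step 8 consumes two molecules of it.

**Step 1**
Reactants: 1 resorcinol
Product: 4 phloroglucinol (benzene-1,3,5-triol), via resorcinol bis(pinacolboryl) ether 2 (not isolated), via 5-borylated resorcinol bis(pinacolboryl) ether 3 (not isolated)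
Conditions: HBpin (3.3 equiv), [Ir(OMe)(cod)]2 (1.5 mol%), dtbpy (3 mol%), THF, 80 °C; then KHSO5 (as Oxone), acetone/H2O, rt
Reagents that add atoms: potassium peroxymonosulfate KHSO5, [K+].[O-]S(=O)(=O)OO (the new oxygen); pinacolborane, [H]B1OC(C)(C)C(C)(C)O1 (boron only in 2 and 3)
Why: Iridium-catalysed C–H borylation is sterically controlled, so after in situ O-borylation only C5 (the one C–H with no ortho substituent) is borylated, and oxidation of the C–B bond with hydrolysis of the O–B bonds gives the triol (one-pot C–H borylation/oxidation).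

**Step 2**
Reactants: 5 4-iodophenol
Product: 6 1-(benzyloxy)-4-iodobenzene
Conditions: BnBr, K2CO3, acetone, reflux
Reagents that add atoms: benzyl bromide, BrCc1ccccc1
Why: Williamson ether synthesis on the phenoxide.

**Step 3**
Reactants: 6 1-(benzyloxy)-4-iodobenzene; 7 ethyl propiolate
Product: 8 ethyl 3-[4-(benzyloxy)phenyl]prop-2-ynoate
Conditions: PdCl2(PPh3)2 (2 mol%), CuI (4 mol%), K2CO3, THF, 60 °C
Reagents that add atoms: none
Why: Sonogashira coupling of an aryl iodide, run with carbonate instead of an amine so that the base does not add to the propiolate.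

**Step 4**
Reactants: 4 phloroglucinol (1.5 equiv); 8 ethyl 3-[4-(benzyloxy)phenyl]prop-2-ynoate
Product: 9 4-[4-(benzyloxy)phenyl]-5,7-dihydroxy-2H-chromen-2-one
Conditions: Pd(OAc)2 (5 mol%), NaOAc, HCO2H, rt
Reagents that add atoms: none
Why: Palladium-catalysed hydroarylation of the alkynoate by the electron-rich phenol followed by lactonisation (Pechmann-type coumarin synthesis); the three ring positions are equivalent, excess phenol suppresses double annulation, and formic acid at rt spares the benzyl ether.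

**Step 5**
Reactants: 9 4-[4-(benzyloxy)phenyl]-5,7-dihydroxy-2H-chromen-2-one
Product: 10 5,7-bis(benzyloxy)-4-[4-(benzyloxy)phenyl]-2H-chromen-2-one
Conditions: BnBr (2.4 equiv), K2CO3, DMF, 50 °C
Reagents that add atoms: benzyl bromide, BrCc1ccccc1
Why: Williamson ether synthesis on both phenols.

**Step 6**
Reactants: 10 5,7-bis(benzyloxy)-4-[4-(benzyloxy)phenyl]-2H-chromen-2-one
Product: 11 (4R)-5,7-bis(benzyloxy)-4-[4-(benzyloxy)phenyl]-3,4-dihydro-2H-chromen-2-one
Conditions: Cu(OAc)2·H2O (3 mol%), DTBM-SEGPHOS (3 mol%, antipode that gives 4R), (EtO)2MeSiH, t-BuOH, toluene, rt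
Reagents that add atoms: none
Why: Copper hydride-catalysed asymmetric conjugate reduction of a 4-arylcoumarin, in which the ligand-bound copper hydride delivers hydride to one face of C4 and so sets the 4R centre.

**Step 7**
Reactants: 12 trichloroethylene; 13 benzyl alcohol
Product: 16 benzyl ethynyl ether, via benzyl (E)-1,2-dichlorovinyl ether 14 (not isolated), via lithium (benzyloxy)acetylide 15 (not isolated)
Conditions: KH, THF, 0 °C → rt; n-BuLi (2.2 equiv), −78 → −40 °C; MeOH (1 equiv), −78 °C; cold pentane/H2O work-up, solution used at once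
Reagents that add atoms: n-butyllithium, [Li]CCCC (lithium only in 15)
Why: Addition–elimination of the alkoxide on trichloroethylene, then dehydrochlorination and chlorine–lithium exchange to the alkoxyacetylide and protonation (Greene ynol ether synthesis).

**Step 8**
Reactants: 17 squaric acid; 13 benzyl alcohol
Product: 18 dibenzyl squarate (3,4-bis(benzyloxy)cyclobut-3-ene-1,2-dione)
Conditions: BnOH (13, 4 equiv), toluene, reflux, Dean–Stark
Reagents that add atoms: benzyl alcohol, OCc1ccccc1 (the second molecule of 13, which supplies the second benzyloxy group)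
Why: Twofold azeotropic esterification of the vinylogous diacid, in which each of the two vinylogous carboxyl carbons takes up one molecule of benzyl alcohol by addition–elimination with loss of water (17 + 2 × 13 → 18 + 2 H2O), the acid catalysing its own esterification.

**Step 9**
Reactants: 18 dibenzyl squarate; 16 benzyl ethynyl ether
Product: 20 2,3,5-tris(benzyloxy)benzene-1,4-diol, via 2,3,5-tris(benzyloxy)-1,4-benzoquinone 19 (not isolated)
Conditions: Ni(cod)2 (10 mol%), PPh3 (20 mol%), toluene, 0 °C → rt, slow addition of 16; then aq. Na2S2O4, EtOAc, rt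
Reagents that add atoms: none
Why: Proposed new method: zerovalent nickel inserts into the strained C1–C2 acyl–acyl bond of the squarate to give a dialkoxymaleoylnickel metallacycle, the electron-rich ynol ether inserts into a Ni–acyl bond and reductive elimination closes the six-membered 1,4-benzoquinone (the key two-carbon ring expansion by C–C activation, regiochemistry irrelevant because 18 is symmetric), which dithionite reduces to the hydroquinone; the closest known reactions are the stoichiometric maleoylcobalt–alkyne quinone synthesis and the zerovalent-nickel-catalysed cyclobutenone + alkyne → phenol ring expansion.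

**Step 10**
Reactants: 20 2,3,5-tris(benzyloxy)benzene-1,4-diol; 8 ethyl 3-[4-(benzyloxy)phenyl]prop-2-ynoate
Product: 21 5,7,8-tris(benzyloxy)-4-[4-(benzyloxy)phenyl]-6-hydroxy-2H-chromen-2-one
Conditions: Pd(OAc)2 (5 mol%), NaOAc, HCO2H, rt, argon
Reagents that add atoms: none
Why: The same palladium-catalysed hydroarylation/lactonisation (Pechmann-type); 20 has a single aromatic C–H and only one hydroxyl ortho to it, so one coumarin can form, and the reducing medium keeps the hydroquinone from oxidising.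

**Step 11**
Reactants: 21 5,7,8-tris(benzyloxy)-4-[4-(benzyloxy)phenyl]-6-hydroxy-2H-chromen-2-one
Product: 22 5,6,7,8-tetrakis(benzyloxy)-4-[4-(benzyloxy)phenyl]-2H-chromen-2-one
Conditions: BnBr, K2CO3, DMF, 60 °C
Reagents that add atoms: benzyl bromide, BrCc1ccccc1
Why: Williamson ether synthesis on the remaining phenol.

**Step 12**
Reactants: 22 5,6,7,8-tetrakis(benzyloxy)-4-[4-(benzyloxy)phenyl]-2H-chromen-2-one
Product: 23 5,6,7,8-tetrakis(benzyloxy)-4-[4-(benzyloxy)phenyl]-3-bromo-2H-chromen-2-one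
Conditions: NBS (1.05 equiv), MeCN, 0 °C → rt, dark
Reagents that add atoms: N-bromosuccinimide, O=C1CCC(=O)N1Br
Why: Electrophilic bromination by addition–elimination at C3, the nucleophilic end of the aryl-substituted enol-ether-like alkene; the fused benzene ring has no C–H left.

**Step 13**
Reactants: 11 (4R)-5,7-bis(benzyloxy)-4-[4-(benzyloxy)phenyl]-3,4-dihydro-2H-chromen-2-one; 23 5,6,7,8-tetrakis(benzyloxy)-4-[4-(benzyloxy)phenyl]-3-bromo-2H-chromen-2-one
Product: 26 (3R,4R)-5,7-bis(benzyloxy)-4-[4-(benzyloxy)phenyl]-3-{5,6,7,8-tetrakis(benzyloxy)-4-[4-(benzyloxy)phenyl]-2-oxo-2H-chromen-3-yl}-3,4-dihydro-2H-chromen-2-one, via lithium lactone enolate 24 (not isolated), via chlorozinc lactone enolate 25 (not isolated)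
Conditions: LiHMDS, THF, −78 °C; ZnCl2, −78 → 0 °C; 23, Pd(dba)2 (5 mol%), Q-Phos (5 mol%), THF, rt → 50 °C
Reagents that add atoms: lithium bis(trimethylsilyl)amide, [Li]N([Si](C)(C)C)[Si](C)(C)C (lithium only in 24); zinc dichloride, Cl[Zn]Cl (zinc and chlorine only in 25)
Why: Palladium-catalysed α-alkenylation of a zinc ester enolate (Reformatsky–Negishi-type coupling); the alkenyl group enters C3 anti to the C4 aryl group, giving the 3,4-trans (3R) centre, which is also the thermodynamic epimer.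

**Step 14**
Reactants: 26 (3R,4R)-5,7-bis(benzyloxy)-4-[4-(benzyloxy)phenyl]-3-{5,6,7,8-tetrakis(benzyloxy)-4-[4-(benzyloxy)phenyl]-2-oxo-2H-chromen-3-yl}-3,4-dihydro-2H-chromen-2-one
Product: 27 (3R,4R)-5,7-dihydroxy-4-(4-hydroxyphenyl)-3-[(3S,4R)-5,6,7,8-tetrahydroxy-4-(4-hydroxyphenyl)-2-oxo-3,4-dihydro-2H-chromen-3-yl]-3,4-dihydro-2H-chromen-2-one (target)
Conditions: H2 (30 bar), Pd(OH)2/C, EtOAc/AcOH, 40 °C; filtration and concentration under argon
Reagents that add atoms: none
Why: Heterogeneous catalytic hydrogenation adds both hydrogens to one face of the tetrasubstituted C3=C4 bond (syn addition, hence 3,4-cis), and with the neighbouring C3–H eclipsing the alkene (allylic 1,3-strain against the 4-aryl group) the bulky diarylmethine carbon shields one face, so hydrogen enters from the lactone-carbonyl side to give (3S,4R); the same catalyst cleaves all eight benzyl ethers by hydrogenolysis.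

**Compound list**
1 | resorcinol | Oc1cccc(O)c1 | starting material
2 | 1,3-bis[(4,4,5,5-tetramethyl-1,3,2-dioxaborolan-2-yl)oxy]benzene | CC1(C)OB(Oc2cccc(OB3OC(C)(C)C(C)(C)O3)c2)OC1(C)C | intermediate
3 | 1,3-bis[(4,4,5,5-tetramethyl-1,3,2-dioxaborolan-2-yl)oxy]-5-(4,4,5,5-tetramethyl-1,3,2-dioxaborolan-2-yl)benzene | CC1(C)OB(Oc2cc(OB3OC(C)(C)C(C)(C)O3)cc(B3OC(C)(C)C(C)(C)O3)c2)OC1(C)C | intermediate
4 | phloroglucinol | Oc1cc(O)cc(O)c1 | intermediate
5 | 4-iodophenol | Oc1ccc(I)cc1 | starting material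
6 | 1-(benzyloxy)-4-iodobenzene | Ic1ccc(OCc2ccccc2)cc1 | intermediate
7 | ethyl propiolate | CCOC(=O)C#C | starting material
8 | ethyl 3-[4-(benzyloxy)phenyl]prop-2-ynoate | CCOC(=O)C#Cc1ccc(OCc2ccccc2)cc1 | intermediate
9 | 4-[4-(benzyloxy)phenyl]-5,7-dihydroxy-2H-chromen-2-one | O=C1C=C(c2ccc(OCc3ccccc3)cc2)c2c(O)cc(O)cc2O1 | intermediate
10 | 5,7-bis(benzyloxy)-4-[4-(benzyloxy)phenyl]-2H-chromen-2-one | O=C1C=C(c2ccc(OCc3ccccc3)cc2)c2c(OCc3ccccc3)cc(OCc3ccccc3)cc2O1 | intermediate
11 | (4R)-5,7-bis(benzyloxy)-4-[4-(benzyloxy)phenyl]-3,4-dihydro-2H-chromen-2-one | O=C1Oc2cc(OCc3ccccc3)cc(OCc3ccccc3)c2[C@@H](c2ccc(OCc3ccccc3)cc2)C1 | intermediate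
12 | trichloroethylene | ClC=C(Cl)Cl | starting material
13 | benzyl alcohol | OCc1ccccc1 | starting material
14 | benzyl (E)-1,2-dichlorovinyl ether | Cl/C=C(/Cl)OCc1ccccc1 | intermediate
15 | lithium (benzyloxy)acetylide | [Li]C#COCc1ccccc1 | intermediate
16 | benzyl ethynyl ether | C#COCc1ccccc1 | intermediate
17 | squaric acid | OC1=C(O)C(=O)C1=O | starting material
18 | dibenzyl squarate | O=C1C(=O)C(OCc2ccccc2)=C1OCc1ccccc1 | intermediate
19 | 2,3,5-tris(benzyloxy)cyclohexa-2,5-diene-1,4-dione | O=C1C=C(OCc2ccccc2)C(=O)C(OCc2ccccc2)=C1OCc1ccccc1 | intermediate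
20 | 2,3,5-tris(benzyloxy)benzene-1,4-diol | Oc1cc(OCc2ccccc2)c(O)c(OCc2ccccc2)c1OCc1ccccc1 | intermediate
21 | 5,7,8-tris(benzyloxy)-4-[4-(benzyloxy)phenyl]-6-hydroxy-2H-chromen-2-one | O=C1C=C(c2ccc(OCc3ccccc3)cc2)c2c(OCc3ccccc3)c(O)c(OCc3ccccc3)c(OCc3ccccc3)c2O1 | intermediate
22 | 5,6,7,8-tetrakis(benzyloxy)-4-[4-(benzyloxy)phenyl]-2H-chromen-2-one | O=C1C=C(c2ccc(OCc3ccccc3)cc2)c2c(OCc3ccccc3)c(OCc3ccccc3)c(OCc3ccccc3)c(OCc3ccccc3)c2O1 | intermediate
23 | 5,6,7,8-tetrakis(benzyloxy)-4-[4-(benzyloxy)phenyl]-3-bromo-2H-chromen-2-one | O=C1C(Br)=C(c2ccc(OCc3ccccc3)cc2)c2c(OCc3ccccc3)c(OCc3ccccc3)c(OCc3ccccc3)c(OCc3ccccc3)c2O1 | intermediate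
24 | lithium (4R)-5,7-bis(benzyloxy)-4-[4-(benzyloxy)phenyl]-4H-chromen-2-olate | [Li]OC1=C[C@H](c2ccc(OCc3ccccc3)cc2)c2c(OCc3ccccc3)cc(OCc3ccccc3)cc2O1 | intermediate
25 | chlorozinc (4R)-5,7-bis(benzyloxy)-4-[4-(benzyloxy)phenyl]-4H-chromen-2-olate | Cl[Zn]OC1=C[C@H](c2ccc(OCc3ccccc3)cc2)c2c(OCc3ccccc3)cc(OCc3ccccc3)cc2O1 | intermediate
26 | (3R,4R)-5,7-bis(benzyloxy)-4-[4-(benzyloxy)phenyl]-3-{5,6,7,8-tetrakis(benzyloxy)-4-[4-(benzyloxy)phenyl]-2-oxo-2H-chromen-3-yl}-3,4-dihydro-2H-chromen-2-one | O=C1Oc2cc(OCc3ccccc3)cc(OCc3ccccc3)c2[C@@H](c2ccc(OCc3ccccc3)cc2)[C@@H]1C1=C(c2ccc(OCc3ccccc3)cc2)c2c(OCc3ccccc3)c(OCc3ccccc3)c(OCc3ccccc3)c(OCc3ccccc3)c2OC1=O | intermediate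
27 | (3R,4R)-5,7-dihydroxy-4-(4-hydroxyphenyl)-3-[(3S,4R)-5,6,7,8-tetrahydroxy-4-(4-hydroxyphenyl)-2-oxo-3,4-dihydro-2H-chromen-3-yl]-3,4-dihydro-2H-chromen-2-one | O=C1Oc2cc(O)cc(O)c2[C@@H](c2ccc(O)cc2)[C@@H]1[C@H]1C(=O)Oc2c(O)c(O)c(O)c(O)c2[C@H]1c1ccc(O)cc1 | target

**Totals**
Total step count: 14.
Longest linear sequence: 7 steps (17 → 18 → 20 → 21 → 22 → 23 → 26 → 27; the branches from 12 and from 5 are equally long).

**Steps most likely to fail, with fallbacks**

Step 9 (the proposed ring expansion). The quinone product may stop nickel turnover, or the ynol ether may oligomerise. The fallback uses known chemistry, sets out from 18 and comes back at 20. 18 is stirred with ClCo(PPh3)3 (monovalent cobalt) in benzene at rt; cobalt inserts into the C1–C2 bond and gives the isolable trivalent-cobalt metallacycle chlorobis(triphenylphosphine)[2,3-bis(benzyloxy)maleoyl]cobalt F1. F1 is treated with 16 and AgBF4 in MeCN (rt to 50 °C), which releases quinone 19, and aqueous Na2S2O4 then gives 20. This is the stoichiometric maleoylcobalt–alkyne quinone synthesis.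

Step 13 (coupling of two hindered partners). The zinc enolate may react sluggishly with the tetrasubstituted alkenyl bromide or open to a ketene. The fallback sets out from 11 and comes back at 26. 11 is deprotonated (LiHMDS, THF, −78 °C) and brominated with NBS to (4R)-5,7-bis(benzyloxy)-4-[4-(benzyloxy)phenyl]-3-bromo-3,4-dihydro-2H-chromen-2-one F2 (both C3 epimers are usable). F2 and the unbrominated coumarin 22 are irradiated (blue LED) with fac-Ir(ppy)3 and 2,6-lutidine in DMF. The lactone α-radical adds to C3 of 22, and the diaryl-stabilised C4 radical is oxidised and loses the C3 proton, giving 26 with the new bond anti to the C4 aryl group. Step 12 is then not needed. This is a photoredox C–H alkylation in place of a cross-coupling.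

Step 14 (hydrogenation of a tetrasubstituted alkene under substrate control). The alkene may resist reduction, or hydrogen may enter from the other face and give the (3R,4S) epimer pair in the saturated half. The fallback sets out from 26 and comes back at 27. The alkene is first reduced under reagent control with the homogeneous cationic iridium catalyst [Ir(cod)(tBu-PHOX)][B(C6H3(CF3)2)4] (ligand antipode selected by screening; H2 50 bar, CH2Cl2, rt). This is still a syn addition and gives the octabenzyl ether (3R,4R)-5,7-bis(benzyloxy)-4-[4-(benzyloxy)phenyl]-3-{(3S,4R)-5,6,7,8-tetrakis(benzyloxy)-4-[4-(benzyloxy)phenyl]-2-oxo-3,4-dihydro-2H-chromen-3-yl}-3,4-dihydro-2H-chromen-2-one F3. F3 is then debenzylated with H2 (1 bar), Pd/C in THF/MeOH to 27.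

**Further compounds**
F1 | step 9 | chlorobis(triphenylphosphine)[2,3-bis(benzyloxy)maleoyl]cobalt | O=C1C(OCc2ccccc2)=C(OCc2ccccc2)C(=O)[Co]1(Cl)([P](c1ccccc1)(c1ccccc1)c1ccccc1)[P](c1ccccc1)(c1ccccc1)c1ccccc1
F2 | step 13 | (4R)-5,7-bis(benzyloxy)-4-[4-(benzyloxy)phenyl]-3-bromo-3,4-dihydro-2H-chromen-2-one (C3 epimers) | O=C1Oc2cc(OCc3ccccc3)cc(OCc3ccccc3)c2[C@@H](c2ccc(OCc3ccccc3)cc2)C1Br
F3 | step 14 | (3R,4R)-5,7-bis(benzyloxy)-4-[4-(benzyloxy)phenyl]-3-{(3S,4R)-5,6,7,8-tetrakis(benzyloxy)-4-[4-(benzyloxy)phenyl]-2-oxo-3,4-dihydro-2H-chromen-3-yl}-3,4-dihydro-2H-chromen-2-one | O=C1Oc2cc(OCc3ccccc3)cc(OCc3ccccc3)c2[C@@H](c2ccc(OCc3ccccc3)cc2)[C@@H]1[C@H]1C(=O)Oc2c(OCc3ccccc3)c(OCc3ccccc3)c(OCc3ccccc3)c(OCc3ccccc3)c2[C@H]1c1ccc(OCc2ccccc2)cc1
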